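**Plan**

1. Last cut: C2–C1′ (flavanone C2 to ring B). This removes the only stereocentre and leaves the achiral chromone 7 and boronic acid 8. C2 (S) is set in the final step by the chiral ligand of a Rh-catalysed 1,4-arylation in a near-neutral medium, so the base-labile centre meets no further reagent.
2. Chromone 7 is cut at O1–C2 and C2–C3 (C2 is one carbon from DMF-DMA) and at C6–CH2 and C8–CH2 (both prenyl groups). All four bonds are made in one flask from the acetophenone bis(1,1-dimethylallyl) ether 4.
3. Enabling feature: with ring C open, O1 and O5 are mirror-related oxygens ortho to C4a. Each has exactly one H-bearing ortho carbon (C8 and C6), and these two carbons flank C7–OMe. The two oxygens therefore carry the prenyl groups as tertiary allyl ethers, which also mask the chelating phenols. A double [3,3] shift delivers the prenyls to C6/C8 and frees the OH that closes ring C; either OH gives the same chromone.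
4. Forward order: ring A is bought (1); O-alkylation and semi-hydrogenation give 4; ring C closes in the cascade (step 3); ring B is joined last (step 4).

Key step: step 3

Assumption: the Rh/(S)-biaryl-bisphosphine catalyst is taken to arylate the chromone face that gives (2S), by analogy with the (S)-ligand/(S)-3-arylcyclohexanone correlation of this reaction class (same spatial sense and same descriptor, since O1 takes the place of the ring CH2); if a calibration run shows the opposite sense, the (R)-ligand is used in step 4.

**Route**

Step 1
Reactants: 1 acetophenone 1-(2,6-dihydroxy-4-methoxyphenyl)ethan-1-one; 2 propargylic chloride 3-chloro-3-methylbut-1-yne (two equivalents are incorporated)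
Product: 3 bis(propargylic) ether 1-{4-methoxy-2,6-bis[(2-methylbut-3-yn-2-yl)oxy]phenyl}ethan-1-one
Conditions: 2 (4 equiv), DBU (4 equiv), CuCl2·2H2O (1 mol%), MeCN, 0 °C to rt
Reagents that add atoms: none
Why: Copper-catalysed propargylic etherification, in which a copper acetylide/allenylidene electrophile from 2 is captured at its tertiary carbon by the DBU-generated phenoxide, should alkylate both OH groups (the second, carbonyl-chelated one more slowly); no stereocentre is formed.

Step 2
Reactants: 3 bis(propargylic) ether
Product: 4 bis(1,1-dimethylallyl) ether 1-{4-methoxy-2,6-bis[(2-methylbut-3-en-2-yl)oxy]phenyl}ethan-1-one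
Conditions: H2 (1 atm), Lindlar catalyst (Pd/CaCO3, Pb-poisoned), quinoline, EtOAc, 0 °C, stopped after uptake of 2 equiv
Reagents that add atoms: none
Why: Lindlar semi-hydrogenation of the two terminal alkynes should stop at the vinyl stage with the poisoned catalyst, leaving the ketone and the aryl ethers untouched; no stereocentre is formed.

Step 3
Reactants: 4 bis(1,1-dimethylallyl) ether
Product: 7 chromone 5-hydroxy-7-methoxy-6,8-bis(3-methylbut-2-en-1-yl)-4H-chromen-4-one, via bis-ether enaminone 5 (not isolated), via diprenyl dihydroxy enaminone 6 (not isolated)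
Conditions: DMF-DMA (2.5 equiv), PhMe, 100 °C; volatiles removed; o-xylene, 140 °C; then AcOH, 60 °C
Reagents that add atoms: N,N-dimethylformamide dimethyl acetal, COC(OC)N(C)C
Why: The methyl ketone condenses with DMF-DMA to the vinylogous amide 5; each aryl 1,1-dimethylallyl ether then undergoes an aromatic Claisen [3,3] shift through a chair transition state to its only H-bearing ortho carbon (C3/C5 of the acetophenone, C8/C6 of the target), and tautomerisation of the dienone gives the ortho-prenyl phenol, so that 6 carries both prenyl groups on the carbons flanking the OMe. A liberated OH then adds to the β-carbon of the enaminone and Me2NH is expelled (promoted by AcOH), which closes the pyranone ring at O1–C2 by a 6-endo-trig addition–elimination. The closest known reaction types are the Claisen rearrangement of aryl 1,1-dimethylallyl ethers to ortho-prenylphenols and the enaminone route from 2-hydroxyacetophenones to chromones; either order of condensation and rearrangement leads to 6. No stereocentre is formed. Regioselectivity is secured by the substrate, because the other ortho position of each ether is the acyl-bearing carbon (a shift there cannot aromatise and should revert) and because the mirror symmetry of 6 makes closure on either OH give the same chromone; chemoselectivity rests on the basic acetal medium of the first stage (no ionisation of the tertiary ethers to isoprene), on removing excess acetal before the phenols appear (no O-methylation) and on a weak acid for the closure (no chroman formation from prenyl and OH).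

Step 4
Reactants: 7 chromone; 8 boronic acid (4-hydroxy-3-methoxyphenyl)boronic acid
Product: 9 target (2S)-5-hydroxy-2-(4-hydroxy-3-methoxyphenyl)-7-methoxy-6,8-bis(3-methylbut-2-en-1-yl)-2,3-dihydro-4H-chromen-4-one
Conditions: [Rh(OH)(cod)]2 (3 mol%), (S)-2,2'-bis[bis(3,4,5-trifluorophenyl)phosphino]-6,6'-dimethoxy-1,1'-biphenyl (6.6 mol%), 8 (3 equiv), PhMe/H2O 10:1, 30–40 °C
Reagents that add atoms: none
Why: In this Hayashi–Miyaura-type Rh-catalysed asymmetric 1,4-addition the aryl–Rh species formed by transmetalation from 8 should insert the chromone C2=C3 bond on the face left open by the C2-symmetric electron-poor bisphosphine, which sets C2 as (S) under catalyst control, and hydrolysis of the oxa-π-allyl rhodium enolate releases the flavanone in a neutral medium in which retro-oxa-Michael racemisation should not operate and the trisubstituted prenyl alkenes do not insert.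

**Compound list**

1 | 1-(2,6-dihydroxy-4-methoxyphenyl)ethan-1-one | CC(=O)c1c(O)cc(OC)cc1O | starting material
2 | 3-chloro-3-methylbut-1-yne | CC(C)(Cl)C#C | starting material
3 | 1-{4-methoxy-2,6-bis[(2-methylbut-3-yn-2-yl)oxy]phenyl}ethan-1-one | CC(=O)c1c(OC(C)(C)C#C)cc(OC)cc1OC(C)(C)C#C | intermediate
4 | 1-{4-methoxy-2,6-bis[(2-methylbut-3-en-2-yl)oxy]phenyl}ethan-1-one | CC(=O)c1c(OC(C)(C)C=C)cc(OC)cc1OC(C)(C)C=C | intermediate
5 | (E)-3-(dimethylamino)-1-{4-methoxy-2,6-bis[(2-methylbut-3-en-2-yl)oxy]phenyl}prop-2-en-1-one | CN(C)/C=C/C(=O)c1c(OC(C)(C)C=C)cc(OC)cc1OC(C)(C)C=C | intermediate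
6 | (E)-3-(dimethylamino)-1-[2,6-dihydroxy-4-methoxy-3,5-bis(3-methylbut-2-en-1-yl)phenyl]prop-2-en-1-one | CN(C)/C=C/C(=O)c1c(O)c(CC=C(C)C)c(OC)c(CC=C(C)C)c1O | intermediate
7 | 5-hydroxy-7-methoxy-6,8-bis(3-methylbut-2-en-1-yl)-4H-chromen-4-one | COc1c(CC=C(C)C)c(O)c2c(occc2=O)c1CC=C(C)C | intermediate
8 | (4-hydroxy-3-methoxyphenyl)boronic acid | COc1cc(B(O)O)ccc1O | starting material
9 | (2S)-5-hydroxy-2-(4-hydroxy-3-methoxyphenyl)-7-methoxy-6,8-bis(3-methylbut-2-en-1-yl)-2,3-dihydro-4H-chromen-4-one | COc1cc([C@@H]2CC(=O)c3c(O)c(CC=C(C)C)c(OC)c(CC=C(C)C)c3O2)ccc1O | target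

**Count**

Total steps: 4. Longest linear sequence: 4 steps (1 → 3 → 4 → 7 → 9).

**Steps most likely to fail, with fallbacks**

Step 3. The tertiary allyl ethers may fragment thermally to phenol and isoprene before they rearrange. A shift into the acyl-bearing ipso position followed by a Cope shift would place a reverse-prenyl group para. Released phenols may be O-methylated by residual acetal, or may cyclise onto a prenyl group during the acid finish. The fallback replaces the sigmatropic delivery by cross-coupling; it sets out from 1 and comes back at 7. Compound 1 is condensed with DMF-DMA and closed with AcOH to 5-hydroxy-7-methoxy-4H-chromen-4-one F1. Electrophilic iodination with N-iodosuccinimide (2.2 equiv, DMF) at the two activated positions should give 5-hydroxy-6,8-diiodo-7-methoxy-4H-chromen-4-one F2. A double Stille coupling with tributyl(3-methylbut-2-en-1-yl)stannane (Pd(PPh3)4, DMF, 90 °C) should then give 7.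

Step 1. Alkylation may stall at the mono-ether, because the remaining OH is hydrogen-bonded to the carbonyl and flanked by the acyl group; forcing conditions may lead to C-propargylation or chromene formation. The fallback gives up O-to-C transfer for direct electrophilic C-prenylation; it sets out from 1 and comes back at 6. Compound 1 is treated with 1-bromo-3-methylbut-2-ene in aqueous KOH at 0 °C, and 1-[2,6-dihydroxy-4-methoxy-3,5-bis(3-methylbut-2-en-1-yl)phenyl]ethan-1-one F3 is separated by chromatography from mono-prenylated and O-prenylated material. Condensation of F3 with DMF-DMA (PhMe, 90 °C) gives 6, which is closed to 7 by the acid finish of step 3.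

Step 4. The 5-hydroxy-4-oxo unit may bind rhodium as an O,O-chelate, and the electron-rich boronic acid may protodeboronate, so conversion may be low. Facial discrimination may be insufficient, or the enolate may open reversibly and erode the enantiomeric purity. The fallback closes ring C by oxa-Michael addition and obtains the enantiomer by resolution; it sets out from 4 and comes back at 9. Claisen–Schmidt condensation of 4 with 3-methoxy-4-(methoxymethoxy)benzaldehyde (KOH, EtOH, rt) gives the chalcone (E)-1-{4-methoxy-2,6-bis[(2-methylbut-3-en-2-yl)oxy]phenyl}-3-[3-methoxy-4-(methoxymethoxy)phenyl]prop-2-en-1-one F4, in which both phenols are masked. Heating (o-xylene, 140 °C) and then NaOAc in EtOH at reflux should bring about the double Claisen shift and 6-endo oxa-Michael closure to the racemic flavanone MOM ether 5-hydroxy-7-methoxy-2-[3-methoxy-4-(methoxymethoxy)phenyl]-6,8-bis(3-methylbut-2-en-1-yl)-2,3-dihydro-4H-chromen-4-one F5. Cleavage of the MOM ether (HCl, MeOH, rt) gives racemic 5-hydroxy-2-(4-hydroxy-3-methoxyphenyl)-7-methoxy-6,8-bis(3-methylbut-2-en-1-yl)-2,3-dihydro-4H-chromen-4-one F6. Preparative chromatography on a chiral stationary phase then gives 9.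

**Further compounds**

F1 | step 3 | 5-hydroxy-7-methoxy-4H-chromen-4-one | COc1cc(O)c2c(occc2=O)c1
F2 | step 3 | 5-hydroxy-6,8-diiodo-7-methoxy-4H-chromen-4-one | COc1c(I)c(O)c2c(occc2=O)c1I
F3 | step 1 | 1-[2,6-dihydroxy-4-methoxy-3,5-bis(3-methylbut-2-en-1-yl)phenyl]ethan-1-one | CC(=O)c1c(O)c(CC=C(C)C)c(OC)c(CC=C(C)C)c1O
F4 | step 4 | (E)-1-{4-methoxy-2,6-bis[(2-methylbut-3-en-2-yl)oxy]phenyl}-3-[3-methoxy-4-(methoxymethoxy)phenyl]prop-2-en-1-one | COCOc1ccc(/C=C/C(=O)c2c(OC(C)(C)C=C)cc(OC)cc2OC(C)(C)C=C)cc1OC
F5 | step 4 | racemic 5-hydroxy-7-methoxy-2-[3-methoxy-4-(methoxymethoxy)phenyl]-6,8-bis(3-methylbut-2-en-1-yl)-2,3-dihydro-4H-chromen-4-one | COCOc1ccc(C2CC(=O)c3c(O)c(CC=C(C)C)c(OC)c(CC=C(C)C)c3O2)cc1OC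
F6 | step 4 | racemic 5-hydroxy-2-(4-hydroxy-3-methoxyphenyl)-7-methoxy-6,8-bis(3-methylbut-2-en-1-yl)-2,3-dihydro-4H-chromen-4-one | COc1cc(C2CC(=O)c3c(O)c(CC=C(C)C)c(OC)c(CC=C(C)C)c3O2)ccc1O
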